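Its constants stand for no real mixture; the run is a simulation.

- The pitfall: 2.00 equiv of nucleophile in west reads as an excess over the electrophile, but one electrophile can cost more than one nucleophile.

| flask | electrophile | nucleophile | time |
|---|---|---|---|
| west | 0.10 M | 2.00 equiv | 2.5 h |
| north-west | 0.10 M | 3.00 equiv | 2.5 h |
| east | 0.10 M | 4.50 equiv | 2.5 h |

    electrophile + nucleophile ⇌ acid set free + target (K1 = 0.18, k1 = 0.0026 L mol⁻¹ s⁻¹)
    nucleophile + acid set free ⇌ protonated nucleophile, settled at all times (K2 = 7400 L mol⁻¹)
    nucleophile + target → over-reaction product (k3 = 0.0050 L mol⁻¹ s⁻¹)

1. part of the electrophile that has reacted at the end, west
2. part of the electrophile that has reacted at the end, north-west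
3. part of the electrophile that has reacted at the end, east
4. what raising the equivalents of nucleophile from its lowest to its highest value here does to the part of the electrophile that has reacted (changes below 5 percentage points count as none) (it rises / it falls / no change)

- Powers of ten sort the steps. In west at the start, the common logarithm of the acid-binding constant times c(nucleophile) is 3.17, so protonated nucleophile outweighs acid set free, and each acid set free takes a second nucleophile.
- The over-reaction constant over the forward constant, a selectivity factor, is 1.92, and target can take a third nucleophile.
- West has a budget number of 0.667; this is the equivalents charged over the 3 nucleophiles that one electrophile costs on its full way to over-reaction product.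
- Below one, nucleophile is the limiting reagent of west. This reckoning reads west at 66.7%.
- East has 1.50, above one, and reads 100%.
- North-west has 1.00, on the border, so it gets a bound and no value: 100%.
- One number is not enough. In west the forward half-life of electrophile, as charged, is 0.37 h, short against 2.5 h, but the forward rate falls as free nucleophile falls. Target still standing in west has cost two nucleophiles, not 3, so west can lie above its budget number.
- The forecast gives 70% (66% to 73%) for west, above this reckoning. It gives 89.5% (86% to 92%) for north-west, 99.1% (97.5% to 99.7%) for east, and for the trend, it rises. Its ground: “2 equiv runs out at about 70% conversion”.
- The simulation gives 70.2% in west, 89.7% in north-west and 99.1% in east; the trend is it rises, by 29 percentage points.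
- West ends 3.5 points above its budget number.
- A neighbour flask, west with 0.500 equiv of nucleophile, has a budget number of 0.167. The neighbour's conversion is 22.1%, higher than that number. At 2.50 h the neighbour holds 16.9% as target and 5.23% as over-reaction product, and 77.9% of its electrophile is still there.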